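## Retrosynthetic overview

1. Target 20 ⇒ global desilylation and Mitsunobu esterification ⇒ dihydrobenzofuran alcohol 17 + p-coumaric acid 18.
2. The dihydrofuran ring (the only ring formed) ⇒ acid cyclodehydration of phenol/benzylic alcohol 16; C-2 is set trans by C-3.
3. 16 ⇒ ozonolysis/NaBH4 of the o-(but-2-enyl)phenol 13, turning the propenyl group into the CH2OH.
4. 13 ⇒ aromatic Claisen [3,3] rearrangement of aryl allyl ether 9, forming the C-3/C-3a bond with 1,3-chirality transfer from a lactate-derived C–O centre.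
5. 9 ⇒ enal 6 + aryl Grignard 8; 6 ⇒ phenol 2 + methyl (R)-lactate 3 (Mitsunobu, then reduction/Wittig).

Assumption: aryl bromide 7 is bought as its TBS ether (catalogue compound); the carbinol centre made in step 4 is a deliberate epimer mixture that step 7 erases.

Abbreviations: TBDPS = tert-butyldiphenylsilyl, TBS = tert-butyldimethylsilyl, TMS = trimethylsilyl, BSA = N,O-bis(trimethylsilyl)acetamide.

## Route

Step 1
Reactants: 1 4-(3-hydroxypropyl)-2-methoxyphenol (dihydroconiferyl alcohol)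
Product: 2 4-[3-(TBDPS-oxy)propyl]-2-methoxyphenol
Conditions: TBDPSCl (1.05 equiv), imidazole, CH2Cl2, 0 °C
Reagents that add atoms: tert-butyl(chloro)diphenylsilane, CC(C)(C)[Si](Cl)(c1ccccc1)c1ccccc1
Why: Chemoselective silylation, because the unhindered primary alcohol reacts with the bulky silyl chloride much faster than the ortho-methoxy (hydrogen-bonded) phenol.

Step 2
Reactants: 2 4-[3-(TBDPS-oxy)propyl]-2-methoxyphenol; 3 methyl (R)-lactate
Product: 4 methyl (2S)-2-{4-[3-(TBDPS-oxy)propyl]-2-methoxyphenoxy}propanoate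
Conditions: PPh3, DIAD, THF, 0 °C → rt
Reagents that add atoms: none
Why: Mitsunobu etherification of the phenol with the activated secondary carbinol of the lactate proceeds by clean SN2 inversion (R → S), so the C–O stereocentre comes from the bought lactate.

Step 3
Reactants: 4 methyl (2S)-2-{4-[3-(TBDPS-oxy)propyl]-2-methoxyphenoxy}propanoate
Product: 6 (2E,4S)-4-{4-[3-(TBDPS-oxy)propyl]-2-methoxyphenoxy}pent-2-enal, via aldehyde 5 (not isolated)
Conditions: DIBAL-H (1.1 equiv), CH2Cl2, −78 °C; then Ph3P=CHCHO (1.3 equiv), −78 → 40 °C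
Reagents that add atoms: (triphenylphosphoranylidene)acetaldehyde, O=CC=P(c1ccccc1)(c1ccccc1)c1ccccc1
Why: Half-reduction of the α-aryloxy ester stops at the chelated aluminium hemiacetal, and the aldehyde released on warming is trapped in the same flask by the stabilised ylide (E-selective Wittig), so the labile α-aryloxy aldehyde is never isolated and the stereocentre is untouched.

Step 4
Reactants: 6 (2E,4S)-4-{4-[3-(TBDPS-oxy)propyl]-2-methoxyphenoxy}pent-2-enal; 7 (4-bromo-2-methoxyphenoxy)(tert-butyl)dimethylsilane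
Product: 9 (1RS,2E,4S)-1-[4-(TBS-oxy)-3-methoxyphenyl]-4-{4-[3-(TBDPS-oxy)propyl]-2-methoxyphenoxy}pent-2-en-1-ol, via Grignard reagent 8 (not isolated)
Conditions: 7, Mg (I2 cat.), THF, 40 °C; then 6, −78 → −40 °C; aq. NH4Cl
Reagents that add atoms: none
Why: Grignard 1,2-addition to the enal is fast at low temperature and leaves the C-4 centre and the E-alkene alone; the new carbinol centre forms unselectively, which does not matter because it is reset in step 7.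

Step 5
Reactants: 9 (1RS,2E,4S)-1-[4-(TBS-oxy)-3-methoxyphenyl]-4-{4-[3-(TBDPS-oxy)propyl]-2-methoxyphenoxy}pent-2-en-1-ol
Product: 13 (1RS,2R,3E)-2-{5-[3-(TBDPS-oxy)propyl]-2-hydroxy-3-methoxyphenyl}-1-[4-(TBS-oxy)-3-methoxyphenyl]pent-3-en-1-ol, via TMS ether 10 (not isolated), via ortho-dienone 11 (not isolated), via bis-TMS ether 12 (not isolated)
Conditions: BSA (3 equiv), PhNEt2, 185 °C, sealed tube; then 1 M HCl, THF/MeOH, 0 °C
Reagents that add atoms: none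
Why: Aromatic Claisen rearrangement to the only free ortho position through a chair transition state with the methyl group equatorial; the suprafacial [3,3] shift transfers the (S) C–O centre across the E-alkene to the new benzylic carbon (future C-3), while BSA masks the sensitive carbinol and traps the phenol so that abnormal Claisen and ionisation pathways are suppressed.

Step 6
Reactants: 13 (1RS,2R,3E)-2-{5-[3-(TBDPS-oxy)propyl]-2-hydroxy-3-methoxyphenyl}-1-[4-(TBS-oxy)-3-methoxyphenyl]pent-3-en-1-ol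
Product: 16 (1RS,2S)-2-{5-[3-(TBDPS-oxy)propyl]-2-hydroxy-3-methoxyphenyl}-1-[4-(TBS-oxy)-3-methoxyphenyl]propane-1,3-diol, via secondary ozonide 14 (not isolated), via lactol 15 (not isolated)
Conditions: O3, CH2Cl2, −78 °C (Sudan Red 7B end point); then NaBH4, MeOH, −78 → 0 °C
Reagents that add atoms: ozone, [O-][O+]=O
Why: Ozonolysis of the only C=C with an indicator end point, followed by in-flask borohydride reduction, converts the propenyl group into CH2OH; the α-aryl aldehyde exists only briefly as its lactol, so the benzylic stereocentre is not epimerised (the S descriptor is only a priority change).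

Step 7
Reactants: 16 (1RS,2S)-2-{5-[3-(TBDPS-oxy)propyl]-2-hydroxy-3-methoxyphenyl}-1-[4-(TBS-oxy)-3-methoxyphenyl]propane-1,3-diol
Product: 17 {(2R,3S)-2-[4-(TBS-oxy)-3-methoxyphenyl]-7-methoxy-5-[3-(TBDPS-oxy)propyl]-2,3-dihydro-1-benzofuran-3-yl}methanol
Conditions: p-TsOH·H2O (10 mol %), 4 Å MS, CH2Cl2, 0 °C → rt
Reagents that add atoms: none
Why: SN1 cycloetherification, in which acid ionises the electron-rich benzylic alcohol of both epimers to one p-silyloxybenzyl cation that the ortho phenol captures anti to the C-3 CH2OH group, so the fixed (3S) centre dictates the kinetically and thermodynamically preferred trans (2R) centre.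

Step 8
Reactants: 17 {(2R,3S)-2-[4-(TBS-oxy)-3-methoxyphenyl]-7-methoxy-5-[3-(TBDPS-oxy)propyl]-2,3-dihydro-1-benzofuran-3-yl}methanol; 18 (E)-4-hydroxycinnamic acid (p-coumaric acid)
Product: 19 {(2R,3S)-2-[4-(TBS-oxy)-3-methoxyphenyl]-7-methoxy-5-[3-(TBDPS-oxy)propyl]-2,3-dihydro-1-benzofuran-3-yl}methyl (2E)-3-(4-hydroxyphenyl)prop-2-enoate
Conditions: PPh3, DIAD, THF, 0 °C → rt
Reagents that add atoms: none
Why: Mitsunobu esterification of the only free alcohol, in which the carboxylic acid (pKa about 4.5) is the pronucleophile and the far less acidic phenol of 18 stays free; the reacting carbon is a primary CH2, so no stereocentre is touched.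

Step 9
Reactants: 19 {(2R,3S)-2-[4-(TBS-oxy)-3-methoxyphenyl]-7-methoxy-5-[3-(TBDPS-oxy)propyl]-2,3-dihydro-1-benzofuran-3-yl}methyl (2E)-3-(4-hydroxyphenyl)prop-2-enoate
Product: 20 [(2R,3S)-2-(4-hydroxy-3-methoxyphenyl)-5-(3-hydroxypropyl)-7-methoxy-2,3-dihydro-1-benzofuran-3-yl]methyl (2E)-3-(4-hydroxyphenyl)prop-2-enoate (CNP0202924.1)
Conditions: TBAF (3 equiv), AcOH (3 equiv), THF, 0 °C → rt
Reagents that add atoms: none
Why: Fluoride-mediated desilylation removes the aryl TBS and the primary TBDPS ether together, and the acetic acid buffer keeps the cinnamate ester intact and prevents phenoxide-driven quinone-methide opening of the dihydrofuran.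

## Compound list

1 | 4-(3-hydroxypropyl)-2-methoxyphenol | COc1cc(CCCO)ccc1O | starting material
2 | 4-[3-(tert-butyldiphenylsilyloxy)propyl]-2-methoxyphenol | COc1cc(CCCO[Si](c2ccccc2)(c2ccccc2)C(C)(C)C)ccc1O | intermediate
3 | methyl (R)-lactate | C[C@@H](O)C(=O)OC | starting material
4 | methyl (2S)-2-{4-[3-(TBDPS-oxy)propyl]-2-methoxyphenoxy}propanoate | C[C@H](Oc1ccc(CCCO[Si](c2ccccc2)(c2ccccc2)C(C)(C)C)cc1OC)C(=O)OC | intermediate
5 | (2S)-2-{4-[3-(TBDPS-oxy)propyl]-2-methoxyphenoxy}propanal | C[C@H](Oc1ccc(CCCO[Si](c2ccccc2)(c2ccccc2)C(C)(C)C)cc1OC)C=O | intermediate (not isolated)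
6 | (2E,4S)-4-{4-[3-(TBDPS-oxy)propyl]-2-methoxyphenoxy}pent-2-enal | C[C@H](Oc1ccc(CCCO[Si](c2ccccc2)(c2ccccc2)C(C)(C)C)cc1OC)/C=C/C=O | intermediate
7 | (4-bromo-2-methoxyphenoxy)(tert-butyl)dimethylsilane | COc1cc(Br)ccc1O[Si](C)(C)C(C)(C)C | starting material
8 | [4-(TBS-oxy)-3-methoxyphenyl]magnesium bromide | COc1cc([Mg]Br)ccc1O[Si](C)(C)C(C)(C)C | intermediate (not isolated)
9 | (1RS,2E,4S)-1-[4-(TBS-oxy)-3-methoxyphenyl]-4-{4-[3-(TBDPS-oxy)propyl]-2-methoxyphenoxy}pent-2-en-1-ol (both C-1 epimers) | C[C@H](Oc1ccc(CCCO[Si](c2ccccc2)(c2ccccc2)C(C)(C)C)cc1OC)/C=C/C(O)c1ccc(O[Si](C)(C)C(C)(C)C)c(OC)c1 | intermediate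
10 | 1-O-TMS ether of 9 | C[C@H](Oc1ccc(CCCO[Si](c2ccccc2)(c2ccccc2)C(C)(C)C)cc1OC)/C=C/C(O[Si](C)(C)C)c1ccc(O[Si](C)(C)C(C)(C)C)c(OC)c1 | intermediate (not isolated)
11 | (6S)-6-{(1RS,2R,3E)-1-[4-(TBS-oxy)-3-methoxyphenyl]-1-(TMS-oxy)pent-3-en-2-yl}-2-methoxy-4-[3-(TBDPS-oxy)propyl]cyclohexa-2,4-dien-1-one | COC1=CC(CCCO[Si](c2ccccc2)(c2ccccc2)C(C)(C)C)=C[C@@H]([C@@H](/C=C/C)C(O[Si](C)(C)C)c2ccc(O[Si](C)(C)C(C)(C)C)c(OC)c2)C1=O | intermediate (not isolated)
12 | bis-TMS ether (phenol O and carbinol O) of 13 | C/C=C/[C@H](c1cc(CCCO[Si](c2ccccc2)(c2ccccc2)C(C)(C)C)cc(OC)c1O[Si](C)(C)C)C(O[Si](C)(C)C)c1ccc(O[Si](C)(C)C(C)(C)C)c(OC)c1 | intermediate (not isolated)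
13 | (1RS,2R,3E)-2-{5-[3-(TBDPS-oxy)propyl]-2-hydroxy-3-methoxyphenyl}-1-[4-(TBS-oxy)-3-methoxyphenyl]pent-3-en-1-ol | C/C=C/[C@H](c1cc(CCCO[Si](c2ccccc2)(c2ccccc2)C(C)(C)C)cc(OC)c1O)C(O)c1ccc(O[Si](C)(C)C(C)(C)C)c(OC)c1 | intermediate
14 | secondary ozonide of 13: (1RS,2R)-2-{5-[3-(TBDPS-oxy)propyl]-2-hydroxy-3-methoxyphenyl}-1-[4-(TBS-oxy)-3-methoxyphenyl]-2-(3-methyl-1,2,4-trioxolan-5-yl)ethan-1-ol (trioxolane epimers) | CC1OOC(O1)[C@H](c1cc(CCCO[Si](c2ccccc2)(c2ccccc2)C(C)(C)C)cc(OC)c1O)C(O)c1ccc(O[Si](C)(C)C(C)(C)C)c(OC)c1 | intermediate (not isolated)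
15 | (3R)-3-{hydroxy[4-(TBS-oxy)-3-methoxyphenyl]methyl}-7-methoxy-5-[3-(TBDPS-oxy)propyl]-2,3-dihydro-1-benzofuran-2-ol (anomers and carbinol epimers) | OC1Oc2c(OC)cc(CCCO[Si](c3ccccc3)(c3ccccc3)C(C)(C)C)cc2[C@@H]1C(O)c1ccc(O[Si](C)(C)C(C)(C)C)c(OC)c1 | intermediate (not isolated)
16 | (1RS,2S)-2-{5-[3-(TBDPS-oxy)propyl]-2-hydroxy-3-methoxyphenyl}-1-[4-(TBS-oxy)-3-methoxyphenyl]propane-1,3-diol | OC[C@H](c1cc(CCCO[Si](c2ccccc2)(c2ccccc2)C(C)(C)C)cc(OC)c1O)C(O)c1ccc(O[Si](C)(C)C(C)(C)C)c(OC)c1 | intermediate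
17 | {(2R,3S)-2-[4-(TBS-oxy)-3-methoxyphenyl]-7-methoxy-5-[3-(TBDPS-oxy)propyl]-2,3-dihydro-1-benzofuran-3-yl}methanol | COc1cc([C@@H]2Oc3c(OC)cc(CCCO[Si](c4ccccc4)(c4ccccc4)C(C)(C)C)cc3[C@H]2CO)ccc1O[Si](C)(C)C(C)(C)C | intermediate
18 | (E)-4-hydroxycinnamic acid (p-coumaric acid) | OC(=O)/C=C/c1ccc(O)cc1 | starting material
19 | {(2R,3S)-2-[4-(TBS-oxy)-3-methoxyphenyl]-7-methoxy-5-[3-(TBDPS-oxy)propyl]-2,3-dihydro-1-benzofuran-3-yl}methyl (2E)-3-(4-hydroxyphenyl)prop-2-enoate | COc1cc([C@@H]2Oc3c(OC)cc(CCCO[Si](c4ccccc4)(c4ccccc4)C(C)(C)C)cc3[C@H]2COC(=O)/C=C/c2ccc(O)cc2)ccc1O[Si](C)(C)C(C)(C)C | intermediate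
20 | [(2R,3S)-2-(4-hydroxy-3-methoxyphenyl)-5-(3-hydroxypropyl)-7-methoxy-2,3-dihydro-1-benzofuran-3-yl]methyl (2E)-3-(4-hydroxyphenyl)prop-2-enoate | COc1cc([C@@H]2Oc3c(OC)cc(CCCO)cc3[C@H]2COC(=O)/C=C/c2ccc(O)cc2)ccc1O | target

## Step count and risks

Total step count: 9. Longest linear sequence: 9 (1 → 20).

The three steps most likely to fail:

**Step 5 (Claisen rearrangement).** The allyl terminus carries a bulky, ionisable silyloxybenzyl group, so the rearrangement may be slow, may compete with elimination, or may lose enantiopurity. The fallback rearranges a simpler ether and brings in the aryl ring afterwards; because the two allyl-terminus substituents swap roles, it uses the other lactate enantiomer. It sets out from 2 and comes back at 16. Mitsunobu reaction of 2 with ethyl (S)-lactate (PPh3, DIAD) gives ethyl (2R)-2-{4-[3-(TBDPS-oxy)propyl]-2-methoxyphenoxy}propanoate F1. One-pot DIBAL-H reduction and Wittig reaction with Ph3P=CHCO2Et gives ethyl (2E,4R)-4-{4-[3-(TBDPS-oxy)propyl]-2-methoxyphenoxy}pent-2-enoate F2. DIBAL-H reduction gives (2E,4R)-4-{4-[3-(TBDPS-oxy)propyl]-2-methoxyphenoxy}pent-2-en-1-ol F3. Its Claisen rearrangement (BSA, PhNEt2, 180 °C, then dilute acid) on this unhindered substrate gives (2S,3E)-2-{5-[3-(TBDPS-oxy)propyl]-2-hydroxy-3-methoxyphenyl}pent-3-en-1-ol F4. Ozonolysis with Me2S work-up gives (3S)-3-(hydroxymethyl)-7-methoxy-5-[3-(TBDPS-oxy)propyl]-2,3-dihydro-1-benzofuran-2-ol F5. Addition of excess Grignard reagent 8 (LaCl3·2LiCl, THF, −78 °C) to the lactol gives 16.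

**Step 3 (one-pot reduction and formyl-Wittig).** The formyl ylide is sluggish, the enal product can be homologated a second time, and aldehyde 5 can partly racemise if it lingers. The fallback goes through the ester oxidation level; it sets out from 4 and comes back at 6. One-pot DIBAL-H reduction and Wittig reaction with the more reactive Ph3P=CHCO2Et gives ethyl (2E,4S)-4-{4-[3-(TBDPS-oxy)propyl]-2-methoxyphenoxy}pent-2-enoate F6. DIBAL-H reduction (2.2 equiv, −78 °C) gives (2E,4S)-4-{4-[3-(TBDPS-oxy)propyl]-2-methoxyphenoxy}pent-2-en-1-ol F7. Allylic oxidation with MnO2 in CH2Cl2 gives 6.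

**Step 8 (Mitsunobu esterification with the unprotected phenolic acid).** The yield may be eroded by O-alkylation or oligomerisation of 18. The fallback builds the cinnamate on the alcohol instead of coupling a preformed acid; it sets out from 17 and comes back at 19. Heating 17 with Meldrum's acid in toluene (100 °C) gives 3-{(2R,3S)-2-[4-(TBS-oxy)-3-methoxyphenyl]-7-methoxy-5-[3-(TBDPS-oxy)propyl]-2,3-dihydro-1-benzofuran-3-yl}methoxy-3-oxopropanoic acid F8. Knoevenagel–Doebner condensation of this malonate half-ester with 4-hydroxybenzaldehyde (pyridine, cat. piperidine, 60 °C) gives, with decarboxylation, the (E)-cinnamate 19.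

## Further compounds

F1 | step 5 | ethyl (2R)-2-{4-[3-(TBDPS-oxy)propyl]-2-methoxyphenoxy}propanoate | C[C@@H](Oc1ccc(CCCO[Si](c2ccccc2)(c2ccccc2)C(C)(C)C)cc1OC)C(=O)OCC
F2 | step 5 | ethyl (2E,4R)-4-{4-[3-(TBDPS-oxy)propyl]-2-methoxyphenoxy}pent-2-enoate | C[C@@H](Oc1ccc(CCCO[Si](c2ccccc2)(c2ccccc2)C(C)(C)C)cc1OC)/C=C/C(=O)OCC
F3 | step 5 | (2E,4R)-4-{4-[3-(TBDPS-oxy)propyl]-2-methoxyphenoxy}pent-2-en-1-ol | C[C@@H](Oc1ccc(CCCO[Si](c2ccccc2)(c2ccccc2)C(C)(C)C)cc1OC)/C=C/CO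
F4 | step 5 | (2S,3E)-2-{5-[3-(TBDPS-oxy)propyl]-2-hydroxy-3-methoxyphenyl}pent-3-en-1-ol | OC[C@H](c1cc(CCCO[Si](c2ccccc2)(c2ccccc2)C(C)(C)C)cc(OC)c1O)/C=C/C
F5 | step 5 | (3S)-3-(hydroxymethyl)-7-methoxy-5-[3-(TBDPS-oxy)propyl]-2,3-dihydro-1-benzofuran-2-ol (anomers) | OC[C@@H]1c2cc(CCCO[Si](c3ccccc3)(c3ccccc3)C(C)(C)C)cc(OC)c2OC1O
F6 | step 3 | ethyl (2E,4S)-4-{4-[3-(TBDPS-oxy)propyl]-2-methoxyphenoxy}pent-2-enoate | C[C@H](Oc1ccc(CCCO[Si](c2ccccc2)(c2ccccc2)C(C)(C)C)cc1OC)/C=C/C(=O)OCC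
F7 | step 3 | (2E,4S)-4-{4-[3-(TBDPS-oxy)propyl]-2-methoxyphenoxy}pent-2-en-1-ol | C[C@H](Oc1ccc(CCCO[Si](c2ccccc2)(c2ccccc2)C(C)(C)C)cc1OC)/C=C/CO
F8 | step 8 | 3-{(2R,3S)-2-[4-(TBS-oxy)-3-methoxyphenyl]-7-methoxy-5-[3-(TBDPS-oxy)propyl]-2,3-dihydro-1-benzofuran-3-yl}methoxy-3-oxopropanoic acid | COc1cc([C@@H]2Oc3c(OC)cc(CCCO[Si](c4ccccc4)(c4ccccc4)C(C)(C)C)cc3[C@H]2COC(=O)CC(=O)O)ccc1O[Si](C)(C)C(C)(C)C
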